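**Plan**
- **Retrosynthesis:** the (M) axis goes back to the racemate, the six phenols to methyl ethers, and the C2=C3 and C2''=C3'' double bonds to tertiary carbinols at C3 and C3''. Then C3–C4 and C3''–C4'' are cut together, next the O1–C2 and O1''–C2'' aryl ether bonds, and last the C3'–C8'' biaryl bond.
- **Enabling feature** (unit 1 is the isoflavone joined through C3' of its ring B, unit 2 the one joined through C8'' of its ring A): in each pyranone ring C, the carbonyl carbon C4 sits on C4a, ortho to the O1-bearing C8a. Its other neighbour C3 carries the aryl group and reaches O1 through C2. A salicylaldehyde O-alkylated with ArC(=O)CH2 therefore already contains O1, C2, C3, C4, C4a and C8a, and the formyl carbon (C4) and the ketone carbon (C3) are the only unconnected pair.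
- **Forward order:** ring A of unit 2 is iodinated and coupled to ring B, so the biaryl comes first. The two keto ether side chains are attached, both rings C close in one carbene-catalysed operation, then water is lost and the methyl groups are removed.
- **Stereochemistry:** C3 and C3'' are transient and uncontrolled. The axis is built racemic and the (M) enantiomer is taken at the end by chromatography on a chiral phase; the (P) fraction can be equilibrated thermally and recycled.

Key step: step 6

Assumption: the C3'–C8'' axis, flanked by the 4'-oxygen, the 7''-oxygen and the O1''-bearing C8a'', rotates slowly enough at or below room temperature for the enantiomers of the racemic target to be separated and stored, as the occurrence of the natural product as a single (M) atropisomer implies.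

Step 1
Reactants: 1 2-hydroxy-4,6-dimethoxybenzaldehyde
Product: 2 2-hydroxy-3-iodo-4,6-dimethoxybenzaldehyde
Conditions: BnMe3N·ICl2 (1.0 equiv), CaCO3, CH2Cl2/MeOH, rt
Reagents that add atoms: benzyltrimethylammonium dichloroiodate, C[N+](C)(C)Cc1ccccc1.Cl[I-]Cl
Why: Electrophilic aromatic iodination of a chelated ortho-hydroxyaryl aldehyde is expected at C3, the carbon between the hydrogen-bonded OH and the 4-OMe group (the preference known from the 6-iodination of 5-hydroxy-7-alkoxyflavones with this reagent), because C5 is screened by the 6-OMe methyl group that the formyl group turns towards it, and one equivalent of reagent limits double iodination.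

Step 2
Reactants: 2 2-hydroxy-3-iodo-4,6-dimethoxybenzaldehyde; 3 (5-acetyl-2-methoxyphenyl)boronic acid
Product: 4 3-(5-acetyl-2-methoxyphenyl)-2-hydroxy-4,6-dimethoxybenzaldehyde
Conditions: Pd(OAc)2 (5 mol %), SPhos (10 mol %), K3PO4 (3 equiv), 1,4-dioxane/H2O, 80 °C
Reagents that add atoms: none
Why: Suzuki–Miyaura coupling with a bulky dialkylbiarylphosphine is established for tri-ortho-substituted biaryls and tolerates free 2-halophenols; boron sits on ring B because a 2,6-dioxygenated arylboronic acid would protodeboronate, and the phenoxide present under the conditions deactivates the adjacent formyl group towards Claisen–Schmidt condensation with the acetyl group.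

Step 3
Reactants: 4 3-(5-acetyl-2-methoxyphenyl)-2-hydroxy-4,6-dimethoxybenzaldehyde
Product: 7 3-[5-(2-bromoacetyl)-2-methoxyphenyl]-2-(tert-butyldimethylsilyloxy)-4,6-dimethoxybenzaldehyde, via dipotassium phenoxide-enolate 5 (not isolated), via bis-TBS aryl ether enol ether 6 (not isolated)
Conditions: KN(SiMe3)2 (2.3 equiv), THF, −78 °C; TBSOTf (2.3 equiv), −78 °C; NBS (1.05 equiv), −78 → −40 °C; pH 7 buffer
Reagents that add atoms: tert-butyldimethylsilyl triflate, CC(C)(C)[Si](C)(C)OS(=O)(=O)C(F)(F)F; N-bromosuccinimide, O=C1CCC(=O)N1Br
Why: The first equivalent of base makes the phenoxide, which turns the formyl group into an unreactive vinylogous carboxylate, the second makes the methyl ketone enolate, and O-silylation of both oxygens followed by NBS bromination of the silyl enol ether (much more nucleophilic at −78 °C than C5–H of ring A, with no free silyl triflate left to start a Mukaiyama aldol reaction) is the standard regiospecific route to an α-bromo ketone and leaves the phenol masked for step 4.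

Step 4
Reactants: 7 3-[5-(2-bromoacetyl)-2-methoxyphenyl]-2-(tert-butyldimethylsilyloxy)-4,6-dimethoxybenzaldehyde; 1 2-hydroxy-4,6-dimethoxybenzaldehyde
Product: 8 2-(tert-butyldimethylsilyloxy)-3-{5-[2-(2-formyl-3,5-dimethoxyphenoxy)acetyl]-2-methoxyphenyl}-4,6-dimethoxybenzaldehyde
Conditions: K2CO3 (1.5 equiv), acetone, 0 °C → rt
Reagents that add atoms: none
Why: Williamson ether synthesis with a highly reactive phenacyl bromide runs at or below room temperature, where the hindered aryl TBS ether survives and prevents self-alkylation of 7, and where base-induced aldol closure of the new keto ether onto its electron-rich formyl group is still slow.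

Step 5
Reactants: 8 2-(tert-butyldimethylsilyloxy)-3-{5-[2-(2-formyl-3,5-dimethoxyphenoxy)acetyl]-2-methoxyphenyl}-4,6-dimethoxybenzaldehyde; 9 2-bromo-1-(4-methoxyphenyl)ethanone
Product: 11 3-{5-[2-(2-formyl-3,5-dimethoxyphenoxy)acetyl]-2-methoxyphenyl}-4,6-dimethoxy-2-[2-(4-methoxyphenyl)-2-oxoethoxy]benzaldehyde (the biaryl bis-O-phenacyl salicylaldehyde), via caesium phenoxide 10 (not isolated)
Conditions: CsF (1.3 equiv), DMF, 0 °C → rt
Reagents that add atoms: none
Why: In this one-pot desilylation–Williamson alkylation of an aryl silyl ether, fluoride frees the phenoxide in the presence of the phenacyl bromide, which traps it at once, so the aldol-prone keto aldehyde units meet only a small excess of a mild base for a short time.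

Step 6
Reactants: 11 biaryl bis-O-phenacyl salicylaldehyde
Product: 12 3-hydroxy-8-[5-(3-hydroxy-5,7-dimethoxy-4-oxochroman-3-yl)-2-methoxyphenyl]-5,7-dimethoxy-3-(4-methoxyphenyl)chroman-4-one (mixture of diastereomers at C3 and C3'' and the axis)
Conditions: 2-(pentafluorophenyl)-6,7-dihydro-5H-pyrrolo[2,1-c][1,2,4]triazol-2-ium tetrafluoroborate (40 mol %), Et3N (40 mol %), degassed toluene (0.02 M), 4 Å MS, 40 °C, Ar
Reagents that add atoms: none
Why: The free triazolylidene adds to each formyl group, a proton shift eased by the electron-poor C6F5 substituent gives the enaminol (Breslow intermediate), its nucleophilic carbon (the future C4 or C4'') attacks the tethered aryl ketone carbon (C3 or C3''), and collapse of the adduct releases the carbene. The closest known reaction type is the carbene-catalysed intramolecular crossed aldehyde–ketone benzoin reaction of O-(2-oxoalkyl)salicylaldehydes to 3-hydroxychroman-4-ones, used here at two sites of one molecule. Both rings C close in the 6-exo-trig mode, with the ketone C=O outside the forming ring. C3 and C3'' form without control, since the catalyst is achiral and the distant axis exerts little bias, which does no harm because both carbons become sp2 in step 7. The step needs chemoselectivity for acyl anion addition over enolate aldol closure to 2-aroylbenzofurans (Rap–Stoermer path) and over intermolecular benzoin coupling. The substrate secures this because its formyl groups, each flanked by two oxygens and fed by three donors, are poor aldol acceptors, only a substoichiometric tertiary amine is present, the α-aryloxy ketones are activated acceptors held at ring-closing distance, and the small flat carbene together with high dilution favours the intramolecular path.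

Step 7
Reactants: 12 biaryl bis(3-aryl-3-hydroxychroman-4-one)
Product: 13 8-[5-(5,7-dimethoxy-4-oxo-4H-chromen-3-yl)-2-methoxyphenyl]-5,7-dimethoxy-3-(4-methoxyphenyl)-4H-chromen-4-one (racemic hexa-O-methylbisoflavolin D)
Conditions: TsOH·H2O (0.5 equiv), toluene, reflux, Dean–Stark
Reagents that add atoms: none
Why: In this acid-catalysed E1 dehydration each tertiary carbinol ionises to a cation stabilised by an aryl ring bearing OMe para to the cationic centre (4'-OMe in unit 1, the anisyl OMe in unit 2), and loss of a C2 proton gives the strongly stabilised chromone vinylogous ester and erases both transient stereocentres.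

Step 8
Reactants: 13 racemic hexa-O-methylbisoflavolin D
Product: 14 racemic bisoflavolin D
Conditions: BBr3 (18 equiv), CH2Cl2, −78 °C → rt; then H2O
Reagents that add atoms: none
Why: Exhaustive aryl methyl ether cleavage with BBr3 is the usual last chemical step for isoflavones and biflavonoids, and the Lewis acid at or below room temperature avoids the hot protic acids that open 5-hydroxychromones and could move the aryl group from C8'' to C6'' by Wessely–Moser rearrangement.

Step 9
Reactants: 14 racemic bisoflavolin D
Product: 15 (M)-bisoflavolin D
Conditions: preparative HPLC, immobilised amylose tris(3,5-dimethylphenylcarbamate) phase, n-hexane/EtOH/0.1 % TFA, 10 °C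
Reagents that add atoms: none
Why: Enantiomer separation of a biaryl atropisomer on a polysaccharide chiral stationary phase is routine and the C3'–C8'' axis is the only stereogenic element; the (M) fraction would be assigned by comparing its ECD curve with a TDDFT calculation and its sign of rotation with that of the natural product, and the low temperature guards against rotation about the axis.

**Compound list**
1 | 2-hydroxy-4,6-dimethoxybenzaldehyde | COc1cc(O)c(C=O)c(OC)c1 | starting material
2 | 2-hydroxy-3-iodo-4,6-dimethoxybenzaldehyde | O=Cc1c(O)c(I)c(OC)cc1OC | intermediate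
3 | (5-acetyl-2-methoxyphenyl)boronic acid | CC(=O)c1ccc(OC)c(B(O)O)c1 | starting material
4 | 3-(5-acetyl-2-methoxyphenyl)-2-hydroxy-4,6-dimethoxybenzaldehyde | O=Cc1c(O)c(-c2cc(C(C)=O)ccc2OC)c(OC)cc1OC | intermediate
5 | dipotassium phenoxide-enolate of 4 (not isolated) | [K+].[K+].C=C([O-])c1ccc(OC)c(c1)-c1c([O-])c(C=O)c(OC)cc1OC | intermediate
6 | 2-(tert-butyldimethylsilyloxy)-3-{5-[1-(tert-butyldimethylsilyloxy)vinyl]-2-methoxyphenyl}-4,6-dimethoxybenzaldehyde (not isolated) | C=C(O[Si](C)(C)C(C)(C)C)c1ccc(OC)c(c1)-c1c(O[Si](C)(C)C(C)(C)C)c(C=O)c(OC)cc1OC | intermediate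
7 | 3-[5-(2-bromoacetyl)-2-methoxyphenyl]-2-(tert-butyldimethylsilyloxy)-4,6-dimethoxybenzaldehyde | BrCC(=O)c1ccc(OC)c(c1)-c1c(O[Si](C)(C)C(C)(C)C)c(C=O)c(OC)cc1OC | intermediate
8 | 2-(tert-butyldimethylsilyloxy)-3-{5-[2-(2-formyl-3,5-dimethoxyphenoxy)acetyl]-2-methoxyphenyl}-4,6-dimethoxybenzaldehyde | O=Cc1c(OC)cc(OC)cc1OCC(=O)c1ccc(OC)c(c1)-c1c(O[Si](C)(C)C(C)(C)C)c(C=O)c(OC)cc1OC | intermediate
9 | 2-bromo-1-(4-methoxyphenyl)ethanone | COc1ccc(cc1)C(=O)CBr | starting material
10 | caesium phenoxide formed from 8 by loss of the silyl group (not isolated) | [Cs+].O=Cc1c(OC)cc(OC)cc1OCC(=O)c1ccc(OC)c(c1)-c1c([O-])c(C=O)c(OC)cc1OC | intermediate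
11 | biaryl bis-O-phenacyl salicylaldehyde, racemic axis | COc1ccc(cc1)C(=O)COc1c(C=O)c(OC)cc(OC)c1-c1cc(ccc1OC)C(=O)COc1cc(OC)cc(OC)c1C=O | intermediate
12 | biaryl bis(3-aryl-3-hydroxychroman-4-one), C3 and C3'' unassigned, mixture of diastereomers | COc1ccc(cc1)C1(O)COc2c(C1=O)c(OC)cc(OC)c2-c1cc(ccc1OC)C1(O)COc2cc(OC)cc(OC)c2C1=O | intermediate
13 | racemic hexa-O-methylbisoflavolin D | COc1ccc(cc1)-c1coc2c(c1=O)c(OC)cc(OC)c2-c1cc(ccc1OC)-c1coc2cc(OC)cc(OC)c2c1=O | intermediate
14 | racemic bisoflavolin D | O=c1c(-c2ccc(O)c(-c3c(O)cc(O)c4c(=O)c(-c5ccc(O)cc5)coc34)c2)coc2cc(O)cc(O)c12 | intermediate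
15 | (M)-bisoflavolin D, (M)-configured C3'–C8'' axis (the axis has no SMILES symbol) | O=c1c(-c2ccc(O)c(-c3c(O)cc(O)c4c(=O)c(-c5ccc(O)cc5)coc34)c2)coc2cc(O)cc(O)c12 | target

**Total step count:** 9
**Longest linear sequence:** 9 steps (1 to 15; compound 1 enters twice, in steps 1 and 4)

**Steps most likely to fail**

**Step 6.** Enaminol formation at the doubly ortho-oxygenated, electron-rich formyl groups may be sluggish. Base-induced aldol cyclisation with loss of water could then take over, or the reaction could stall after a single closure.

The fallback forms the same two bonds reductively instead of by umpolung. It sets out from 11. A twofold intramolecular pinacol coupling with low-valent titanium (TiCl4/Zn, THF, 0 °C, stopped at the diol stage before deoxygenation) would give the bis(3-arylchroman-3,4-diol) F1. IBX in DMSO at rt then oxidises only the secondary benzylic carbinols at C4 and C4'', without glycol cleavage. The sequence comes back to the route at 12.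

**Step 3.** Three processes may intervene: aldol addition of the enolate to formyl groups, bromination of ring A at C5, or early loss of the aryl silyl ether.

The fallback makes the O1–C2 ether of unit 1 before the biaryl bond, on a ring B that has no electron-rich neighbour. It sets out from 1.
- Williamson alkylation with commercial 2-bromo-1-(3-bromo-4-methoxyphenyl)ethanone F2 (K2CO3, acetone, rt) gives 2-[2-(3-bromo-4-methoxyphenyl)-2-oxoethoxy]-4,6-dimethoxybenzaldehyde F3.
- The formyl group is masked (HC(OMe)3, cat. PPTS, MeOH) as the dimethyl acetal F4, so that no aldol acceptor is present under basic coupling conditions.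
- Miyaura borylation (B2pin2, Pd(dppf)Cl2, KOAc, dioxane, 80 °C) gives the pinacol boronate F5.
- Suzuki–Miyaura coupling with 2 under the conditions of step 2 gives the biaryl phenol acetal F6.
- Work-up with dilute aqueous acid hydrolyses F6 to the biaryl phenol dialdehyde F7.
- Alkylation of F7 with 9 (K2CO3, DMF, rt) comes back to the route at 11.

**Step 9.** Tailing of the hexaphenol on the chiral phase may prevent clean separation, and slow rotation about the axis during evaporation may erode the enantiomeric purity.

The fallback moves the resolution one stage earlier. It sets out from 13, which is less polar and carries larger ortho groups at the axis. Its enantiomers are separated on the same type of phase to give (M)-hexa-O-methylbisoflavolin D F8. The CIP ranking at both ends of the axis (C8a'' over C7'', C4' over C2') is not changed by O-methylation, so the descriptor carries over. Demethylation with BBr3 kept between −78 and 0 °C comes back to the route at 15.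

**Further compounds**
F1 | step 6 | bis(3-arylchroman-3,4-diol), stereocentres unassigned | COc1ccc(cc1)C1(O)COc2c(C1O)c(OC)cc(OC)c2-c1cc(ccc1OC)C1(O)COc2cc(OC)cc(OC)c2C1O
F2 | step 3 | 2-bromo-1-(3-bromo-4-methoxyphenyl)ethanone | COc1ccc(cc1Br)C(=O)CBr
F3 | step 3 | 2-[2-(3-bromo-4-methoxyphenyl)-2-oxoethoxy]-4,6-dimethoxybenzaldehyde | COc1ccc(cc1Br)C(=O)COc1cc(OC)cc(OC)c1C=O
F4 | step 3 | dimethyl acetal of F3 | COc1ccc(cc1Br)C(=O)COc1cc(OC)cc(OC)c1C(OC)OC
F5 | step 3 | pinacol boronate from F4 | COc1ccc(cc1B1OC(C)(C)C(C)(C)O1)C(=O)COc1cc(OC)cc(OC)c1C(OC)OC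
F6 | step 3 | biaryl phenol acetal | COC(OC)c1c(OC)cc(OC)cc1OCC(=O)c1ccc(OC)c(c1)-c1c(O)c(C=O)c(OC)cc1OC
F7 | step 3 | biaryl phenol dialdehyde | O=Cc1c(OC)cc(OC)cc1OCC(=O)c1ccc(OC)c(c1)-c1c(O)c(C=O)c(OC)cc1OC
F8 | step 9 | (M)-hexa-O-methylbisoflavolin D, (M) axis (no SMILES symbol) | COc1ccc(cc1)-c1coc2c(c1=O)c(OC)cc(OC)c2-c1cc(ccc1OC)-c1coc2cc(OC)cc(OC)c2c1=O
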